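**Retrosynthetic overview**

1. The target is read as two C12 halves of identical (3R,4S) configuration, a quinone-methide pyran unit (left) and a lactone unit (right), joined C7–CH(CH3)–C7. Both are numbered as isochromenes (C1, O2, C3, C4, C4a, C5–C8, C8a), and the same numbers are used for the open precursors.
2. Last disconnection: the left pyran ring, by removal of C1 (bonds C1–C8a and C1–O2, C1 from an orthoformate). In the same flask, just before it, the C7(left)–CH(CH3) bond is made by catalyst-controlled addition of the open left-half triol to the ortho-quinone methide of a 7-vinyl lactone.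
3. Triol and lactone both come from one benzyl-protected (2R,3S)-3-arylbutan-2-ol (aryl Grignard opening of (2S,3S)-2,3-dimethyloxirane, then Mitsunobu inversion). The lactone carbon enters by bromination, lithiation and CO2.
4. Ring order: the two benzene rings are bought, the lactone ring is closed in step 8, the left pyran ring last, in step 12.
5. Enabling feature: in the open left half, C8a is the only unsubstituted aromatic carbon of the whole coupled molecule, para to the oxygen on C6 and ortho to the oxygen on C8, and O2, C3, C4, C4a and C8a lack only C1 to complete the six-membered ring. C7 of each half lies between two phenolic oxygens, which makes the right C7-vinyl group a quinone-methide precursor and the left C7 its nucleophile.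

Key step: step 12

Assumption: the sense of induction of the chiral phosphoric acid in step 12 cannot be read from the structure; the catalyst enantiomer that furnishes the linker configuration of the target is the one used.
Assumption: 1-bromo-3,5-bis(benzyloxy)benzene and (2S,3S)-2,3-dimethyloxirane are taken as purchasable.

**Route**

Step 1
Reactants: 1 1-bromo-3,5-bis(benzyloxy)benzene
Product: 3 2,4-bis(benzyloxy)-6-bromobenzaldehyde, via iminium salt 2 (not isolated)
Conditions: POCl3, DMF, 0 → 80 °C; then H2O
Reagents that add atoms: N,N-dimethylformamide CN(C)C=O; water O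
Why: Vilsmeier–Haack formylation should enter next to bromine, the position para to one benzyloxy group and ortho to the other, and not the more hindered, only ortho-activated carbon between the two ethers.

Step 2
Reactants: 3 2,4-bis(benzyloxy)-6-bromobenzaldehyde
Product: 4 1,5-bis(benzyloxy)-3-bromo-2-methylbenzene
Conditions: Et3SiH (3 equiv), CF3CO2H, CH2Cl2, 0 °C → rt
Reagents that add atoms: none
Why: Ionic hydrogenation, in which the benzylic cation stabilised by the ortho and para ether oxygens is reduced twice by the silane, should turn the formyl group into the future C5 methyl while aryl bromide and benzyl ethers survive the short acid exposure.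

Step 3
Reactants: 4 1,5-bis(benzyloxy)-3-bromo-2-methylbenzene; 5 (2S,3S)-2,3-dimethyloxirane
Product: 7 (2S,3S)-3-[3,5-bis(benzyloxy)-2-methylphenyl]butan-2-ol, via aryl Grignard reagent 6 (not isolated)
Conditions: Mg, THF, 50 °C; then CuI (10 mol%), 5, −30 → 0 °C; aq NH4Cl
Reagents that add atoms: none
Why: Copper-catalysed SN2 opening of the C2-symmetric epoxide by the aryl Grignard reagent (both epoxide carbons are equivalent) proceeds with inversion at the attacked carbon, which sets the benzylic centre (future C4) with the S descriptor and leaves the carbinol centre S.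

Step 4
Reactants: 7 (2S,3S)-3-[3,5-bis(benzyloxy)-2-methylphenyl]butan-2-ol
Product: 8 (2R,3S)-3-[3,5-bis(benzyloxy)-2-methylphenyl]butan-2-yl 4-nitrobenzoate
Conditions: 4-O2NC6H4CO2H, PPh3, diisopropyl azodicarboxylate, toluene, 0 °C → rt
Reagents that add atoms: 4-nitrobenzoic acid O=C(O)c1ccc(cc1)[N+](=O)[O-]
Why: Mitsunobu reaction, in which 4-nitrobenzoate displaces the alkoxyphosphonium ion by SN2, inverts the carbinol centre from S to R (future C3) and so gives the threo arrangement that corresponds to trans-3,4-dimethyl rings.

Step 5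
Reactants: 8 (2R,3S)-3-[3,5-bis(benzyloxy)-2-methylphenyl]butan-2-yl 4-nitrobenzoate
Product: 9 (2R,3S)-3-[3,5-bis(benzyloxy)-2-methylphenyl]butan-2-ol
Conditions: K2CO3 (0.2 equiv), MeOH/THF, rt
Reagents that add atoms: none
Why: Base-catalysed transesterification (methanolysis) of the activated 4-nitrobenzoate should release the alcohol at the acyl carbon, so neither stereocentre is touched.

Step 6
Reactants: 9 (2R,3S)-3-[3,5-bis(benzyloxy)-2-methylphenyl]butan-2-ol
Product: 10 (2R,3S)-3-(3,5-dihydroxy-2-methylphenyl)butan-2-ol
Conditions: H2 (1 atm), Pd/C, EtOAc/MeOH, rt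
Reagents that add atoms: none
Why: Hydrogenolysis of the two benzyl ethers over Pd/C should give the triol cleanly, since the homobenzylic alcohol and the benzylic C–H centre carry no hydrogenolysable bond.

Step 7
Reactants: 9 (2R,3S)-3-[3,5-bis(benzyloxy)-2-methylphenyl]butan-2-ol
Product: 11 (2R,3S)-3-[3,5-bis(benzyloxy)-2-bromo-6-methylphenyl]butan-2-ol
Conditions: NBS, MeCN, 0 °C, dark
Reagents that add atoms: N-bromosuccinimide O=C1CCC(=O)N1Br
Why: Electrophilic aromatic bromination should go to C8a, which is para to one benzyloxy group and ortho to the other, and not to the carbon between the two ethers, which is only ortho-activated.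

Step 8
Reactants: 11 (2R,3S)-3-[3,5-bis(benzyloxy)-2-bromo-6-methylphenyl]butan-2-ol
Product: 14 (3R,4S)-6,8-bis(benzyloxy)-3,4,5-trimethyl-3,4-dihydro-1H-isochromen-1-one, via dilithio species 12 (not isolated), via hydroxy acid 13 (not isolated)
Conditions: nBuLi (2.2 equiv), THF, −78 °C; CO2, −78 °C → rt; 2 M HCl; then TsOH (cat.), toluene, 60 °C
Reagents that add atoms: carbon dioxide O=C=O
Why: Bromine–lithium exchange on the lithium alkoxide, carboxylation of the aryllithium and acid-catalysed lactonisation (6-exo-trig attack of the secondary hydroxyl on the carboxyl group) should close the lactone ring with both stereocentres unchanged.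

Step 9
Reactants: 14 (3R,4S)-6,8-bis(benzyloxy)-3,4,5-trimethyl-3,4-dihydro-1H-isochromen-1-one
Product: 15 (3R,4S)-6,8-dihydroxy-3,4,5-trimethyl-3,4-dihydro-1H-isochromen-1-one
Conditions: H2 (1 atm), Pd/C, EtOAc/MeOH, rt
Reagents that add atoms: none
Why: Hydrogenolysis of the benzyl ethers should free both phenols without affecting the lactone, whose C3–O bond is not benzylic.

Step 10
Reactants: 15 (3R,4S)-6,8-dihydroxy-3,4,5-trimethyl-3,4-dihydro-1H-isochromen-1-one
Product: 16 (3R,4S)-6,8-dihydroxy-7-iodo-3,4,5-trimethyl-3,4-dihydro-1H-isochromen-1-one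
Conditions: NIS, MeCN, 0 °C
Reagents that add atoms: N-iodosuccinimide O=C1CCC(=O)N1I
Why: Electrophilic aromatic iodination can only take place at C7, the single unsubstituted ring carbon, which is activated by both ortho hydroxyl groups.

Step 11
Reactants: 16 (3R,4S)-6,8-dihydroxy-7-iodo-3,4,5-trimethyl-3,4-dihydro-1H-isochromen-1-one
Product: 17 (3R,4S)-7-ethenyl-6,8-dihydroxy-3,4,5-trimethyl-3,4-dihydro-1H-isochromen-1-one
Conditions: CH2=CHSnBu3, Pd(PPh3)4 (5 mol%), BHT (cat.), toluene, 90 °C
Reagents that add atoms: tributyl(ethenyl)stannane C=C[Sn](CCCC)(CCCC)CCCC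
Why: Stille coupling under neutral conditions tolerates the free phenols and the lactone and should install the vinyl group that serves as the latent ortho-quinone methide.

Step 12
Reactants: 17 (3R,4S)-7-ethenyl-6,8-dihydroxy-3,4,5-trimethyl-3,4-dihydro-1H-isochromen-1-one; 10 (2R,3S)-3-(3,5-dihydroxy-2-methylphenyl)butan-2-ol
Product: 20 dicitrinone H, via open adduct 18 (not isolated), via ethoxy acetal 19 (not isolated)
Conditions: 3,3'-bis(2,4,6-triisopropylphenyl)-1,1'-binaphthyl-2,2'-diyl hydrogen phosphate (10 mol%, the enantiomer that gives the S linker centre of 18), ClCH2CH2Cl, 0 °C → rt; then HC(OEt)3, CF3CO2H, 0 °C → rt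
Reagents that add atoms: triethyl orthoformate CCOC(OCC)OCC
Why: The phosphoric acid protonates the electron-rich vinyl group of 17 to an ortho-quinone methide (either flanking hydroxyl can become the carbonyl and both forms lead to the same adduct) and C7 of 10, the carbon between its two hydroxyls, adds to it, the closest known reaction type being chiral phosphoric acid-catalysed Friedel–Crafts addition of phenols to ortho-quinone methides generated from ortho-hydroxystyrenes. The linker stereocentre is set by the catalyst, which binds the quinone methide carbonyl and a phenolic OH of 10 in one chiral pocket, the four ring stereocentres being too remote to compete. Site selectivity for C7 over C8a of 10 is needed and should follow from C8a being flanked by the branched side chain while C7 lies between two small hydroxyls, and 17 has no free ring carbon with which to condense with itself. On addition of HC(OEt)3 and acid the secondary hydroxyl of 18 exchanges into the orthoformate and the tethered dialkoxycarbenium ion is attacked by C8a, the only aromatic C–H left in the molecule, in a 6-endo-trig oxa-Pictet–Spengler closure (the known orthoformate formylation–cyclisation of citrinin-type resorcinol alcohols) to give acetal 19. Loss of ethanol from 19 gives the hydrogen-bonded quinone methide, in which C1 ends as an sp2 carbon, so no further stereocentre arises and C3 and C4 are not touched. The acid is kept mild and the temperature low to avoid retro-Friedel–Crafts exchange at the doubly benzylic linker.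

**Compound list**

1 | 1-bromo-3,5-bis(benzyloxy)benzene | Brc1cc(OCc2ccccc2)cc(OCc2ccccc2)c1 | starting material
2 | {[2,4-bis(benzyloxy)-6-bromophenyl]methylidene}dimethylammonium dichlorophosphate (not isolated) | C[N+](C)=Cc1c(Br)cc(OCc2ccccc2)cc1OCc1ccccc1.[O-]P(=O)(Cl)Cl | intermediate
3 | 2,4-bis(benzyloxy)-6-bromobenzaldehyde | O=Cc1c(Br)cc(OCc2ccccc2)cc1OCc1ccccc1 | intermediate
4 | 1,5-bis(benzyloxy)-3-bromo-2-methylbenzene | Cc1c(Br)cc(OCc2ccccc2)cc1OCc1ccccc1 | intermediate
5 | (2S,3S)-2,3-dimethyloxirane | C[C@@H]1O[C@H]1C | starting material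
6 | [3,5-bis(benzyloxy)-2-methylphenyl]magnesium bromide (not isolated) | Cc1c([Mg]Br)cc(OCc2ccccc2)cc1OCc1ccccc1 | intermediate
7 | (2S,3S)-3-[3,5-bis(benzyloxy)-2-methylphenyl]butan-2-ol | C[C@H](O)[C@@H](C)c1cc(OCc2ccccc2)cc(OCc2ccccc2)c1C | intermediate
8 | (2R,3S)-3-[3,5-bis(benzyloxy)-2-methylphenyl]butan-2-yl 4-nitrobenzoate | C[C@@H](OC(=O)c1ccc(cc1)[N+](=O)[O-])[C@@H](C)c1cc(OCc2ccccc2)cc(OCc2ccccc2)c1C | intermediate
9 | (2R,3S)-3-[3,5-bis(benzyloxy)-2-methylphenyl]butan-2-ol | C[C@@H](O)[C@@H](C)c1cc(OCc2ccccc2)cc(OCc2ccccc2)c1C | intermediate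
10 | (2R,3S)-3-(3,5-dihydroxy-2-methylphenyl)butan-2-ol | C[C@@H](O)[C@@H](C)c1cc(O)cc(O)c1C | intermediate
11 | (2R,3S)-3-[3,5-bis(benzyloxy)-2-bromo-6-methylphenyl]butan-2-ol | C[C@@H](O)[C@@H](C)c1c(Br)c(OCc2ccccc2)cc(OCc2ccccc2)c1C | intermediate
12 | lithium (2R,3S)-3-[3,5-bis(benzyloxy)-2-lithio-6-methylphenyl]butan-2-olate (not isolated) | C[C@@H](O[Li])[C@@H](C)c1c([Li])c(OCc2ccccc2)cc(OCc2ccccc2)c1C | intermediate
13 | 2,4-bis(benzyloxy)-6-[(2S,3R)-3-hydroxybutan-2-yl]-5-methylbenzoic acid (not isolated) | C[C@@H](O)[C@@H](C)c1c(C(=O)O)c(OCc2ccccc2)cc(OCc2ccccc2)c1C | intermediate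
14 | (3R,4S)-6,8-bis(benzyloxy)-3,4,5-trimethyl-3,4-dihydro-1H-isochromen-1-one | Cc1c(OCc2ccccc2)cc(OCc2ccccc2)c2c1[C@H](C)[C@@H](C)OC2=O | intermediate
15 | (3R,4S)-6,8-dihydroxy-3,4,5-trimethyl-3,4-dihydro-1H-isochromen-1-one | Cc1c(O)cc(O)c2c1[C@H](C)[C@@H](C)OC2=O | intermediate
16 | (3R,4S)-6,8-dihydroxy-7-iodo-3,4,5-trimethyl-3,4-dihydro-1H-isochromen-1-one | Cc1c(O)c(I)c(O)c2c1[C@H](C)[C@@H](C)OC2=O | intermediate
17 | (3R,4S)-7-ethenyl-6,8-dihydroxy-3,4,5-trimethyl-3,4-dihydro-1H-isochromen-1-one | Cc1c(O)c(C=C)c(O)c2c1[C@H](C)[C@@H](C)OC2=O | intermediate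
18 | (3R,4S)-7-[(1S)-1-{2,6-dihydroxy-4-[(2S,3R)-3-hydroxybutan-2-yl]-3-methylphenyl}ethyl]-6,8-dihydroxy-3,4,5-trimethyl-3,4-dihydro-1H-isochromen-1-one (not isolated) | C[C@@H](O)[C@@H](C)c1cc(O)c([C@H](C)c2c(O)c(C)c3c(c2O)C(=O)O[C@H](C)[C@H]3C)c(O)c1C | intermediate
19 | (3R,4S)-7-[(1S)-1-[(3R,4S)-1-ethoxy-6,8-dihydroxy-3,4,5-trimethyl-3,4-dihydro-1H-isochromen-7-yl]ethyl]-6,8-dihydroxy-3,4,5-trimethyl-3,4-dihydro-1H-isochromen-1-one, both epimers at the acetal carbon (not isolated) | CCOC1O[C@H](C)[C@@H](C)c2c(C)c(O)c([C@H](C)c3c(O)c(C)c4c(c3O)C(=O)O[C@H](C)[C@H]4C)c(O)c12 | intermediate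
20 | dicitrinone H, (3R,4S)-6,8-dihydroxy-7-[(1R)-1-[(3R,4S)-6-hydroxy-3,4,5-trimethyl-8-oxo-4,8-dihydro-3H-isochromen-7-yl]ethyl]-3,4,5-trimethyl-3,4-dihydro-1H-isochromen-1-one (the linker has the same spatial arrangement as in 18 and 19; the descriptor changes from S to R because the ring priorities change on dearomatisation) | CC1=C2C(=CO[C@H](C)[C@H]2C)C(=O)C([C@H](C)c2c(O)c(C)c3c(c2O)C(=O)O[C@H](C)[C@H]3C)=C1O | target

**Step count and risks**

Total step count: 12. Longest linear sequence: 11 steps (steps 1–5 and 7–12).

Steps most likely to fail: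

1. Step 12. What may go wrong: attack of the quinone methide at C8a or at a hydroxyl oxygen of 10, low facial selectivity at the linker carbon, or acid-induced exchange at the linker during the orthoformate stage. The fallback sets out from 10 and 17 and comes back to the route at 20. Triol 10 alone is treated with HC(OEt)3 and CF3CO2H, the same formylation–cyclodehydration now run before the coupling, to give the quinone methide (3R,4S)-6-hydroxy-3,4,5-trimethyl-4,8-dihydro-3H-isochromen-8-one F1, a vinylogous acid whose only nucleophilic carbon is C7. F1 is then added under the same chiral phosphoric acid, of whichever handedness delivers the linker configuration of the target, to the ortho-quinone methide formed from 17 (conjugate addition of a cyclic 1,3-dicarbonyl-type nucleophile to an ortho-quinone methide), which should give 20 with no strong acid used after the linker bond exists.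

2. Step 11. What may go wrong: reductive loss of iodine during the coupling, or heat- and acid-induced oligomerisation of the electron-rich vinylresorcinol during coupling or isolation. The fallback sets out from 15 and comes back to the route at 18, inside step 12. Rieche formylation (Cl2CHOMe, TiCl4, CH2Cl2, 0 °C) at C7, the only free ring carbon, should give (3R,4S)-6,8-dihydroxy-3,4,5-trimethyl-1-oxo-3,4-dihydro-1H-isochromene-7-carbaldehyde F2. Addition of MeMgBr (excess, THF, −78 → 0 °C; the bis-phenoxide deactivates the lactone carbonyl) should give (3R,4S)-6,8-dihydroxy-7-(1-hydroxyethyl)-3,4,5-trimethyl-3,4-dihydro-1H-isochromen-1-one F3 as a mixture of carbinol epimers. F3 takes the place of 17 in step 12: the phosphoric acid dehydrates both epimers to the same ortho-quinone methide, so the mixture should converge on 18.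

3. Step 4. What may go wrong: elimination to the conjugated styrene, or aryl participation leading to retention at the hindered carbinol. The fallback sets out from 7 and comes back to the route at 9. Oxidation with Dess–Martin periodinane (NaHCO3, CH2Cl2, 0 °C) should give (3S)-3-[3,5-bis(benzyloxy)-2-methylphenyl]butan-2-one F4 without enolisation of the benzylic centre. Reduction with LiBH(sBu)3 (THF, −78 °C) should then deliver hydride in the Felkin–Anh sense, anti to the aryl group, to give the (2R,3S) alcohol 9.

Further compounds
F1 | step 12 | (3R,4S)-6-hydroxy-3,4,5-trimethyl-4,8-dihydro-3H-isochromen-8-one | CC1=C2C(=CO[C@H](C)[C@H]2C)C(=O)C=C1O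
F2 | step 11 | (3R,4S)-6,8-dihydroxy-3,4,5-trimethyl-1-oxo-3,4-dihydro-1H-isochromene-7-carbaldehyde | Cc1c(O)c(C=O)c(O)c2c1[C@H](C)[C@@H](C)OC2=O
F3 | step 11 | (3R,4S)-6,8-dihydroxy-7-(1-hydroxyethyl)-3,4,5-trimethyl-3,4-dihydro-1H-isochromen-1-one, both carbinol epimers | Cc1c(O)c(C(C)O)c(O)c2c1[C@H](C)[C@@H](C)OC2=O
F4 | step 4 | (3S)-3-[3,5-bis(benzyloxy)-2-methylphenyl]butan-2-one | CC(=O)[C@@H](C)c1cc(OCc2ccccc2)cc(OCc2ccccc2)c1C
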